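The oxolane is disconnected at O1–C5, the benzylic C–O bond that lies para to the phenol of one guaiacyl ring: such a p-hydroxybenzyl ether is the adduct of a p-quinone methide and an alcohol. The ring carbons C3–C4–C5 are therefore stored as a trans,trans γ-aryl-γ-butyrolactone whose α-carbon carries the future C2 as an anti-aldol carbinol. In the key step fluoride frees the phenoxide, the lactone carboxylate leaves from C5 by 1,6-elimination, and the C2 hydroxyl closes the oxolane by 5-exo oxa-1,6-addition, setting C5 and transposing lactone into tetrahydrofuran in one operation. An Evans aldol and a boron aldol with the same silylated vanillin set the other three stereocentres.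

Key step: step 6

Remark: 1, 2 and 4 are taken as catalogue compounds (4 is O-silylated vanillin). Oxolane locants for 12 and 13 count C2 as the carbinol-derived benzylic carbon and C5 as the carbon bonded in step 6; in the target the C2 aryl is cis to both CH2OH groups and the C5 aryl is trans to them. TBS = tert-butyldimethylsilyl, Piv = 2,2-dimethylpropanoyl.

Step 1
Reactants: 1 (S)-4-benzyl-1,3-oxazolidin-2-one; 2 methyl 4-chloro-4-oxobutanoate
Product: 3 methyl 4-[(4S)-4-benzyl-2-oxo-1,3-oxazolidin-3-yl]-4-oxobutanoate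
Conditions: n-BuLi, THF, −78 °C; then 2, −78 → 0 °C
Reagents that add atoms: none
Why: N-Acylation of the lithiated oxazolidinone by the acid chloride (standard Evans auxiliary loading) is much faster than attack on the methyl ester at −78 °C, and no stereocentre is created.

Step 2
Reactants: 3 methyl 4-[(4S)-4-benzyl-2-oxo-1,3-oxazolidin-3-yl]-4-oxobutanoate; 4 4-(TBS-oxy)-3-methoxybenzaldehyde
Product: 6 (4S)-4-benzyl-3-{[(2S,3S)-2-[4-(TBS-oxy)-3-methoxyphenyl]-5-oxooxolan-3-yl]carbonyl}-1,3-oxazolidin-2-one, via syn-aldol hydroxy ester 5 (not isolated)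
Conditions: Bu2BOTf, i-Pr2NEt, CH2Cl2, −78 → 0 °C; 4, −78 → 0 °C; then H2O2, MeOH, NaH2PO4/Na2HPO4 buffer (pH 7), 0 °C → rt
Reagents that add atoms: none
Why: Evans syn-aldol reaction: the (Z)-boron enolate forms selectively at the imide α-CH2 and reacts through a Zimmerman–Traxler chair on the enolate face opposite the auxiliary benzyl group, setting the (3S,4S) pair of 5, whose aldolate oxygen then lactonises onto the methyl ester to give the trans-4,5-disubstituted γ-lactone (residual hydroxy ester should close on brief exposure to catalytic pyridinium p-toluenesulfonate).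

Step 3
Reactants: 6 (4S)-4-benzyl-3-{[(2S,3S)-2-[4-(TBS-oxy)-3-methoxyphenyl]-5-oxooxolan-3-yl]carbonyl}-1,3-oxazolidin-2-one
Product: 7 (4R,5S)-5-[4-(TBS-oxy)-3-methoxyphenyl]-4-(hydroxymethyl)oxolan-2-one
Conditions: NaBH4, THF/H2O (4:1), 0 °C
Reagents that add atoms: none
Why: Reductive cleavage of the N-acyl oxazolidinone: borohydride attacks the activated exocyclic imide carbonyl much faster than the γ-lactone, releasing the primary alcohol and the recoverable auxiliary without touching either stereocentre, and the hydroxymethyl lactone formed is the more substituted, thermodynamically preferred lactone should any translactonisation occur.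

Step 4
Reactants: 7 (4R,5S)-5-[4-(TBS-oxy)-3-methoxyphenyl]-4-(hydroxymethyl)oxolan-2-one
Product: 8 [(2S,3R)-2-[4-(TBS-oxy)-3-methoxyphenyl]-5-oxooxolan-3-yl]methyl 2,2-dimethylpropanoate
Conditions: PivCl, pyridine, DMAP (cat.), CH2Cl2, 0 °C → rt
Reagents that add atoms: pivaloyl chloride, CC(C)(C)C(=O)Cl
Why: DMAP-catalysed O-acylation of the primary alcohol installs a non-enolisable ester that blocks translactonisation, tolerates the boron enolate and fluoride steps, and is removed by the final hydride reduction; no stereocentre is involved.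

Step 5
Reactants: 8 [(2S,3R)-2-[4-(TBS-oxy)-3-methoxyphenyl]-5-oxooxolan-3-yl]methyl 2,2-dimethylpropanoate; 4 4-(TBS-oxy)-3-methoxybenzaldehyde
Product: 9 [(2S,3R,4R)-2-[4-(TBS-oxy)-3-methoxyphenyl]-4-{(S)-[4-(TBS-oxy)-3-methoxyphenyl](hydroxy)methyl}-5-oxooxolan-3-yl]methyl 2,2-dimethylpropanoate
Conditions: c-Hex2BOTf, Et3N, CH2Cl2, −78 °C; 4, −78 → 0 °C; then H2O2, MeOH, NaH2PO4/Na2HPO4 buffer (pH 7), 0 °C
Reagents that add atoms: none
Why: Dicyclohexylboron-mediated anti-selective aldol reaction: the lactone can only give the (E)-enol borinate, which reacts through a Zimmerman–Traxler chair (aryl equatorial) to give the anti (S)-carbinol, while the aldehyde approaches the enolate face opposite the adjacent CH2OPiv group, placing the new side chain trans to it.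

Step 6
Reactants: 9 [(2S,3R,4R)-2-[4-(TBS-oxy)-3-methoxyphenyl]-4-{(S)-[4-(TBS-oxy)-3-methoxyphenyl](hydroxy)methyl}-5-oxooxolan-3-yl]methyl 2,2-dimethylpropanoate
Product: 12 (2S,3R,4R,5S)-2,5-bis(4-hydroxy-3-methoxyphenyl)-4-[(pivaloyloxy)methyl]oxolane-3-carboxylic acid, via bis-phenol lactone 10 (not isolated), via quinone methide acid 11 (not isolated)
Conditions: CsF, DMF (0.01 M), 0 °C → rt; then AcOH
Reagents that add atoms: none
Why: CsF cleaves both aryl silyl ethers; the phenoxide para to the lactone C–O bond expels the carboxylate by 1,6-elimination to give p-quinone methide 11, and the side-chain benzylic hydroxyl adds to the methide carbon (oxa-1,6-conjugate addition), so the lactone is transposed into the oxolane. The closest known reaction types are fluoride-triggered p-quinone methide generation from p-silyloxybenzyl esters and the quinone methide cyclisations used for 2,5-diaryltetrahydrofuran lignans. The oxolane closes in a 5-exo-trig mode, with oxygen attacking the exocyclic methide carbon. The single new stereocentre C5 is controlled by allylic 1,3-strain in 11: the C4–H eclipses the methide double bond, the tethered oxygen attacks the face on the side of C3, and the aryl group ends up trans to CH2OPiv, which is also the thermodynamically preferred arrangement because the three existing substituents are all cis on the other face. The step needs C5 and not C2 to be the electrophilic centre and the secondary hydroxyl, not the carboxylate, to be the final nucleophile; only C5 carries a leaving group (hydroxide at C2 is not expelled under these mild conditions, so C2 keeps its configuration), and re-closure by the carboxylate is reversible whereas ether formation is not and is driven by the gain of a carboxylate for a phenoxide. High dilution suppresses intermolecular phenoxide addition to the methide.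

Step 7
Reactants: 12 (2S,3R,4R,5S)-2,5-bis(4-hydroxy-3-methoxyphenyl)-4-[(pivaloyloxy)methyl]oxolane-3-carboxylic acid
Product: 13 [(2S,3S,4R,5S)-2,5-bis(4-hydroxy-3-methoxyphenyl)oxolane-3,4-diyl]dimethanol
Conditions: LiAlH4, THF, 0 → 50 °C; then aq. KNaC4H4O6
Reagents that add atoms: none
Why: Hydride reduction converts the carboxylic acid (as its aluminate carboxylate) into the primary alcohol and cleaves the pivalate in the same operation, while the phenoxides and the benzylic ethers are inert to LiAlH4, so all four stereocentres are carried through unchanged.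

Compound list
1 | (S)-4-benzyl-1,3-oxazolidin-2-one | O=C1N[C@@H](Cc2ccccc2)CO1 | starting material
2 | methyl 4-chloro-4-oxobutanoate | COC(=O)CCC(Cl)=O | starting material
3 | methyl 4-[(4S)-4-benzyl-2-oxo-1,3-oxazolidin-3-yl]-4-oxobutanoate | COC(=O)CCC(=O)N1[C@@H](Cc2ccccc2)COC1=O | intermediate
4 | 4-[(tert-butyldimethylsilyl)oxy]-3-methoxybenzaldehyde | COc1cc(C=O)ccc1O[Si](C)(C)C(C)(C)C | starting material
5 | methyl (3S,4S)-3-[(4S)-4-benzyl-2-oxo-1,3-oxazolidine-3-carbonyl]-4-[4-(TBS-oxy)-3-methoxyphenyl]-4-hydroxybutanoate (syn-aldol hydroxy ester) | COC(=O)C[C@@H]([C@H](O)c1ccc(O[Si](C)(C)C(C)(C)C)c(OC)c1)C(=O)N1[C@@H](Cc2ccccc2)COC1=O | intermediate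
6 | (4S)-4-benzyl-3-{[(2S,3S)-2-[4-(TBS-oxy)-3-methoxyphenyl]-5-oxooxolan-3-yl]carbonyl}-1,3-oxazolidin-2-one (aryl and acyl trans) | O=C1O[C@H](c2ccc(O[Si](C)(C)C(C)(C)C)c(OC)c2)[C@@H](C(=O)N2[C@@H](Cc3ccccc3)COC2=O)C1 | intermediate
7 | (4R,5S)-5-[4-(TBS-oxy)-3-methoxyphenyl]-4-(hydroxymethyl)oxolan-2-one | O=C1O[C@H](c2ccc(O[Si](C)(C)C(C)(C)C)c(OC)c2)[C@@H](CO)C1 | intermediate
8 | [(2S,3R)-2-[4-(TBS-oxy)-3-methoxyphenyl]-5-oxooxolan-3-yl]methyl 2,2-dimethylpropanoate | O=C1O[C@H](c2ccc(O[Si](C)(C)C(C)(C)C)c(OC)c2)[C@@H](COC(=O)C(C)(C)C)C1 | intermediate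
9 | [(2S,3R,4R)-2-[4-(TBS-oxy)-3-methoxyphenyl]-4-{(S)-[4-(TBS-oxy)-3-methoxyphenyl](hydroxy)methyl}-5-oxooxolan-3-yl]methyl 2,2-dimethylpropanoate (all-trans lactone, anti-aldol carbinol) | O=C1O[C@H](c2ccc(O[Si](C)(C)C(C)(C)C)c(OC)c2)[C@@H](COC(=O)C(C)(C)C)[C@@H]1[C@H](O)c1ccc(O[Si](C)(C)C(C)(C)C)c(OC)c1 | intermediate
10 | [(2S,3R,4R)-2-(4-hydroxy-3-methoxyphenyl)-4-[(S)-hydroxy(4-hydroxy-3-methoxyphenyl)methyl]-5-oxooxolan-3-yl]methyl 2,2-dimethylpropanoate (bis-phenol lactone, present as phenoxide) | O=C1O[C@H](c2ccc(O)c(OC)c2)[C@@H](COC(=O)C(C)(C)C)[C@@H]1[C@H](O)c1ccc(O)c(OC)c1 | intermediate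
11 | (2R,3R)-2-[(S)-hydroxy(4-hydroxy-3-methoxyphenyl)methyl]-4-(3-methoxy-4-oxocyclohexa-2,5-dien-1-ylidene)-3-[(pivaloyloxy)methyl]butanoic acid (quinone methide acid, present as carboxylate; methide C=C geometry not defined) | OC(=O)[C@@H]([C@H](O)c1ccc(O)c(OC)c1)[C@H](COC(=O)C(C)(C)C)C=C1C=CC(=O)C(OC)=C1 | intermediate
12 | (2S,3R,4R,5S)-2,5-bis(4-hydroxy-3-methoxyphenyl)-4-[(pivaloyloxy)methyl]oxolane-3-carboxylic acid (C2 aryl, C3 CO2H and C4 CH2OPiv cis; C5 aryl trans) | COc1cc([C@H]2O[C@H](c3ccc(O)c(OC)c3)[C@@H](COC(=O)C(C)(C)C)[C@H]2C(=O)O)ccc1O | intermediate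
13 | [(2S,3S,4R,5S)-2,5-bis(4-hydroxy-3-methoxyphenyl)oxolane-3,4-diyl]dimethanol | COc1cc([C@H]2O[C@H](c3ccc(O)c(OC)c3)[C@@H](CO)[C@H]2CO)ccc1O | target

Total steps: 7. Longest linear sequence: 7 steps (1 → 13).

Steps most likely to fail

Step 6. What may go wrong: tautomerisation of the quinone methide to the p-hydroxystyrene, or retro-aldol cleavage of the β-hydroxy lactone under the basic fluoride conditions, could outrun the ring closure, which is slowed by the three cis substituents. Fallback (sets out from 8, returns to the route at 13): the oxolane is closed from an open-chain 1,4-diol by acid-mediated benzylic etherification, with the two arenes differentiated. The boron aldol of step 5 is run on 8 with 4-(benzyloxy)-3-methoxybenzaldehyde (COc1cc(C=O)ccc1OCc1ccccc1) to give the O-benzyl aldol lactone F1. LiAlH4 (THF, 0 °C) reduces lactone and pivalate to the tetraol F2. TBSCl/imidazole (2.1 equiv, DMF, 0 °C) silylates the two primary alcohols to give the bis-silyl ether F3. K2CO3/MeOH removes only the aryl silyl ether to give the phenol F4. Catalytic pyridinium p-toluenesulfonate (CH2Cl2, 0 °C) should ionise only the p-hydroxybenzylic alcohol, through the neutral quinone methide, and the other benzylic hydroxyl closes the ring trans to the neighbouring silyloxymethyl group to give the oxolane F5. Bu4NF (THF) gives the diol F6, and hydrogenolysis of the aryl benzyl ether (H2, Pd/C, EtOAc) gives 13.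

Step 5. What may go wrong: incomplete boron enolisation of the lactone, or leakage through open transition states, would erode the anti selectivity at the carbinol. Fallback (sets out from 8, returns at 9): aldol addition of the lithium enolate of 8 (LiN(i-Pr)2, THF, −78 °C) to 4 gives 9 together with its (R)-carbinol epimer F7. Dess–Martin periodinane converts the mixture into the single 3-aroyl lactone F8, whose trans ring configuration is the thermodynamic one. Corey–Bakshi–Shibata reduction (the 2-methyl-CBS-oxazaborolidine antipode that gives 9, BH3·SMe2, THF, −30 °C) should then set the (S)-carbinol under reagent control and return 9.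

Step 3. What may go wrong: competing hydride reduction of the lactone, or base-induced β-elimination that opens the γ-aryl lactone through the imide enolate, before the imide is consumed. Fallback (sets out from 6, returns at 7): LiOH/H2O2 (THF/H2O, 0 °C) hydrolyses the imide to the lactone acid F9 with recovery of 1, and BH3·SMe2 (THF, 0 °C) reduces the carboxylic acid chemoselectively in the presence of the lactone to give 7.

Further compounds
F1 | step 6 | [(2S,3R,4R)-4-{(S)-[4-(benzyloxy)-3-methoxyphenyl](hydroxy)methyl}-2-[4-(TBS-oxy)-3-methoxyphenyl]-5-oxooxolan-3-yl]methyl 2,2-dimethylpropanoate | O=C1O[C@H](c2ccc(O[Si](C)(C)C(C)(C)C)c(OC)c2)[C@@H](COC(=O)C(C)(C)C)[C@@H]1[C@H](O)c1ccc(OCc2ccccc2)c(OC)c1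
F2 | step 6 | (1S,2S,3R,4S)-1-[4-(benzyloxy)-3-methoxyphenyl]-4-[4-(TBS-oxy)-3-methoxyphenyl]-2,3-bis(hydroxymethyl)butane-1,4-diol | O[C@H](c1ccc(O[Si](C)(C)C(C)(C)C)c(OC)c1)[C@@H](CO)[C@@H](CO)[C@H](O)c1ccc(OCc2ccccc2)c(OC)c1
F3 | step 6 | (1S,2S,3R,4S)-1-[4-(benzyloxy)-3-methoxyphenyl]-4-[4-(TBS-oxy)-3-methoxyphenyl]-2,3-bis[(TBS-oxy)methyl]butane-1,4-diol | O[C@H](c1ccc(O[Si](C)(C)C(C)(C)C)c(OC)c1)[C@@H](CO[Si](C)(C)C(C)(C)C)[C@@H](CO[Si](C)(C)C(C)(C)C)[C@H](O)c1ccc(OCc2ccccc2)c(OC)c1
F4 | step 6 | (1S,2S,3R,4S)-1-[4-(benzyloxy)-3-methoxyphenyl]-4-(4-hydroxy-3-methoxyphenyl)-2,3-bis[(TBS-oxy)methyl]butane-1,4-diol | O[C@H](c1ccc(O)c(OC)c1)[C@@H](CO[Si](C)(C)C(C)(C)C)[C@@H](CO[Si](C)(C)C(C)(C)C)[C@H](O)c1ccc(OCc2ccccc2)c(OC)c1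
F5 | step 6 | 4-{(2S,3R,4S,5S)-5-[4-(benzyloxy)-3-methoxyphenyl]-3,4-bis[(TBS-oxy)methyl]oxolan-2-yl}-2-methoxyphenol | COc1cc([C@H]2O[C@H](c3ccc(O)c(OC)c3)[C@@H](CO[Si](C)(C)C(C)(C)C)[C@H]2CO[Si](C)(C)C(C)(C)C)ccc1OCc1ccccc1
F6 | step 6 | [(2S,3S,4R,5S)-2-[4-(benzyloxy)-3-methoxyphenyl]-5-(4-hydroxy-3-methoxyphenyl)oxolane-3,4-diyl]dimethanol | COc1cc([C@H]2O[C@H](c3ccc(O)c(OC)c3)[C@@H](CO)[C@H]2CO)ccc1OCc1ccccc1
F7 | step 5 | [(2S,3R,4R)-2-[4-(TBS-oxy)-3-methoxyphenyl]-4-{(R)-[4-(TBS-oxy)-3-methoxyphenyl](hydroxy)methyl}-5-oxooxolan-3-yl]methyl 2,2-dimethylpropanoate | O=C1O[C@H](c2ccc(O[Si](C)(C)C(C)(C)C)c(OC)c2)[C@@H](COC(=O)C(C)(C)C)[C@@H]1[C@@H](O)c1ccc(O[Si](C)(C)C(C)(C)C)c(OC)c1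
F8 | step 5 | [(2S,3R,4R)-4-[4-(TBS-oxy)-3-methoxybenzoyl]-2-[4-(TBS-oxy)-3-methoxyphenyl]-5-oxooxolan-3-yl]methyl 2,2-dimethylpropanoate | O=C1O[C@H](c2ccc(O[Si](C)(C)C(C)(C)C)c(OC)c2)[C@@H](COC(=O)C(C)(C)C)[C@@H]1C(=O)c1ccc(O[Si](C)(C)C(C)(C)C)c(OC)c1
F9 | step 3 | (2S,3S)-2-[4-(TBS-oxy)-3-methoxyphenyl]-5-oxooxolane-3-carboxylic acid | O=C1O[C@H](c2ccc(O[Si](C)(C)C(C)(C)C)c(OC)c2)[C@@H](C(=O)O)C1
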